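Labdane numbering is used. Ring A is disconnected at C1–C10 and C3–C4: its unfunctionalised C1–C2–C3 trimethylene bridge spans the two methyl-bearing quaternary carbons C-4 and C-10, which flank C-5 in a 1,3-relationship. Both bonds are made in one flask by a (3+3) annulation of 1-chloro-3-iodopropane onto a 1,3-bis-enolate (α′-enolate of the C-9 enone, then ester enolate at C-4) of a keto ester made from (R)-carvone, which supplies ring B, C-17, C-5 and C-4/C-18/C-19. Angular methylation then sets the cis ring fusion; a formaldehyde ene reaction and a B-alkyl Suzuki coupling complete C-9 and the butenolide.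

Key step: step 4

Remark: C-19 is the acetoxymethyl carbon, C-18 the methyl on C-4 and C-20 the methyl on C-10; the SMILES is read as a cis-fused decalin with H-5, C-20, C-19 and C-11 on one face, and 3-bromofuran-2(5H)-one is taken as a purchasable building block.

Step 1
Reactants: 1 (R)-(−)-carvone
Product: 2 (5R)-2-methyl-5-(2-methyloxiran-2-yl)cyclohex-2-en-1-one (both epimers at the oxirane carbon)
Conditions: mCPBA, CH2Cl2, 0 °C
Reagents that add atoms: 3-chloroperoxybenzoic acid (mCPBA), OOC(=O)c1cccc(Cl)c1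
Why: Prilezhaev epoxidation, in which the electron-rich isopropenyl alkene reacts and the electron-poor enone alkene does not; the new oxirane stereocentre is unselective and is erased in steps 2 to 4.

Step 2
Reactants: 2 (5R)-2-methyl-5-(2-methyloxiran-2-yl)cyclohex-2-en-1-one
Product: 3 2-[(1R)-4-methyl-5-oxocyclohex-3-en-1-yl]propanal (both epimers at C-2 of the propanal)
Conditions: BF3·OEt2 (0.2 equiv), CH2Cl2, −40 to 0 °C
Reagents that add atoms: none
Why: Meinwald rearrangement, in which Lewis acid opening to the tertiary cation at C-4 and a 1,2-hydride shift give the α-branched aldehyde; the C-4 stereocentre is lost on enolisation in step 4.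

Step 3
Reactants: 3 2-[(1R)-4-methyl-5-oxocyclohex-3-en-1-yl]propanal
Product: 4 methyl 2-[(1R)-4-methyl-5-oxocyclohex-3-en-1-yl]propanoate (both epimers at C-2)
Conditions: KHSO5 (as 2KHSO5·KHSO4·K2SO4), MeOH, rt
Reagents that add atoms: potassium peroxymonosulfate, [K+].[O-]OS(=O)(=O)O; methanol, CO
Why: Oxidative esterification of an aliphatic aldehyde by peroxymonosulfate in methanol (through the hemiacetal), to which the enone should be inert.

Step 4
Reactants: 4 methyl 2-[(1R)-4-methyl-5-oxocyclohex-3-en-1-yl]propanoate; 5 1-chloro-3-iodopropane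
Product: 7 methyl (1R,8aR)-1,6-dimethyl-5-oxo-1,2,3,4,4a,5,8,8a-octahydronaphthalene-1-carboxylate (C-4a epimers), via C-10 chloropropyl keto ester 6 (not isolated)
Conditions: LiN(i-Pr)2 (1.05 equiv), THF, −78 °C; 5 (1.1 equiv), DMPU, −78 to −20 °C; then LiN(i-Pr)2 (2.2 equiv), −78 °C to rt
Reagents that add atoms: none
Why: One equivalent of LiN(i-Pr)2 gives only the kinetic cross-conjugated α′-enolate of the enone (C-10), which displaces iodide from 5 (C1–C10); the further base deprotonates C-10 again and the ester α-carbon C-4, and the ester enolate, the only carbon nucleophile that can reach the chloride through a six-membered transition state, displaces it (C3–C4). This is a (3+3) annulation of a 1,3-bis-enolate with a propane-1,3-diyl biselectrophile, the closest known reaction type being the double alkylation of ketone and ester dianions with 1,3-dihalides. Ring A closes in the 6-(enolexo)-exo-tet mode. The quaternary centre C-4 is controlled by C-5 through allylic 1,3-strain: H-5 eclipses the enolate C4=C(OLi)OMe bond, C-10 with its tether and C-6 lie on opposite faces, so C-3 arrives on the C-10 face and the ester ends cis to H-5 and the methyl cis to C-6; C-10 forms as an epimer mixture that converges in step 5. The step needs chemoselectivity between the halides (iodide first, chloride second) and between the nucleophiles (ketone enolate intermolecularly, ester enolate intramolecularly), which the order of base addition and the four-membered ring that C-alkylation by the ketone enolate would require should secure.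

Step 5
Reactants: 7 methyl (1R,8aR)-1,6-dimethyl-5-oxo-1,2,3,4,4a,5,8,8a-octahydronaphthalene-1-carboxylate
Product: 8 methyl (1R,4aR,8aR)-1,4a,6-trimethyl-5-oxo-1,2,3,4,4a,5,8,8a-octahydronaphthalene-1-carboxylate (cis-fused)
Conditions: LiN(i-Pr)2 (1.1 equiv), THF, −78 °C; MeI, DMPU, −78 to 0 °C
Reagents that add atoms: iodomethane, CI
Why: Kinetic α′-deprotonation (C-10 carries the only α-hydrogen left) and enolate C-alkylation, in which MeI should enter anti to the adjacent quaternary C-4, whose axial methyl shields the other face, and so syn to H-5, giving the cis-fused decalin as in classical angular alkylations of 1-decalone enolates.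

Step 6
Reactants: 8 methyl (1R,4aR,8aR)-1,4a,6-trimethyl-5-oxo-1,2,3,4,4a,5,8,8a-octahydronaphthalene-1-carboxylate
Product: 10 methyl (1R,4aR,8aR)-1,4a,6-trimethyl-5-(trifluoromethanesulfonyloxy)-1,2,3,4,4a,7,8,8a-octahydronaphthalene-1-carboxylate, via lithium enolate 9 (not isolated)
Conditions: LiBH(s-Bu)3, THF, −78 °C; then PhNTf2, −78 to 0 °C
Reagents that add atoms: N-phenylbis(trifluoromethanesulfonimide), O=S(=O)(N(c1ccccc1)S(=O)(=O)C(F)(F)F)C(F)(F)F
Why: Conjugate hydride reduction of the β-unsubstituted enone gives the C8–C9 enolate regiospecifically (C-10 is quaternary), and O-sulfonylation traps it as the enol triflate; the ester should not be reduced at −78 °C.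

Step 7
Reactants: 10 methyl (1R,4aR,8aR)-1,4a,6-trimethyl-5-(trifluoromethanesulfonyloxy)-1,2,3,4,4a,7,8,8a-octahydronaphthalene-1-carboxylate
Product: 11 methyl (1R,4aS,8aR)-1,4a,6-trimethyl-1,2,3,4,4a,7,8,8a-octahydronaphthalene-1-carboxylate
Conditions: Pd(OAc)2 (5 mol %), PPh3, HCO2H, n-Bu3N, DMF, 60 °C
Reagents that add atoms: none
Why: Palladium-catalysed formate reduction of an enol triflate (oxidative addition to zerovalent palladium, formate decarboxylation, reductive elimination) replaces OTf by H and leaves the trisubstituted C8=C9 alkene.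

Step 8
Reactants: 11 methyl (1R,4aS,8aR)-1,4a,6-trimethyl-1,2,3,4,4a,7,8,8a-octahydronaphthalene-1-carboxylate
Product: 12 methyl (1R,4aR,5R,8aR)-5-(hydroxymethyl)-1,4a-dimethyl-6-methylidenedecahydronaphthalene-1-carboxylate
Conditions: Me2AlCl (2 equiv), (CH2O)n, CH2Cl2, 0 °C to rt
Reagents that add atoms: paraformaldehyde (formaldehyde), C=O
Why: Lewis acid promoted carbonyl-ene reaction, in which C-11 bonds to the less substituted alkene carbon C-9 and a hydrogen is transferred from the C-17 methyl (cis to H-9, away from quaternary C-10) to create the exocyclic C8=C17 alkene; the enophile should approach C-9 anti to the pseudoaxial C-1 on C-10, so that C-11 ends cis to the C-10 methyl.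

Step 9
Reactants: 12 methyl (1R,4aR,5R,8aR)-5-(hydroxymethyl)-1,4a-dimethyl-6-methylidenedecahydronaphthalene-1-carboxylate
Product: 13 methyl (1R,4aR,5R,8aR)-5-formyl-1,4a-dimethyl-6-methylidenedecahydronaphthalene-1-carboxylate
Conditions: Dess–Martin periodinane, NaHCO3, CH2Cl2, 0 °C
Reagents that add atoms: none
Why: Dess–Martin oxidation of the primary homoallylic alcohol under buffered conditions should give the β,γ-unsaturated aldehyde without epimerising C-9 or moving the alkene.

Step 10
Reactants: 13 methyl (1R,4aR,5R,8aR)-5-formyl-1,4a-dimethyl-6-methylidenedecahydronaphthalene-1-carboxylate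
Product: 14 methyl (1R,4aR,5R,8aR)-5-ethenyl-1,4a-dimethyl-6-methylidenedecahydronaphthalene-1-carboxylate
Conditions: Ph3PCH3Br, KN(SiMe3)2, THF, 0 °C; then 13, −78 to 0 °C
Reagents that add atoms: methyltriphenylphosphonium bromide, C[P+](c1ccccc1)(c1ccccc1)c1ccccc1.[Br-]
Why: Wittig methylenation with the non-stabilised ylide at low temperature should be faster than enolisation of the aldehyde, so C-9 and the exocyclic alkene are kept; the methyl ester does not react.

Step 11
Reactants: 14 methyl (1R,4aR,5R,8aR)-5-ethenyl-1,4a-dimethyl-6-methylidenedecahydronaphthalene-1-carboxylate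
Product: 15 [(1R,4aR,5R,8aR)-5-ethenyl-1,4a-dimethyl-6-methylidenedecahydronaphthalen-1-yl]methanol
Conditions: LiAlH4, Et2O, 0 °C to rt
Reagents that add atoms: none
Why: Hydride reduction of the hindered neopentyl-type ester to the primary alcohol; the isolated alkenes are inert.

Step 12
Reactants: 15 [(1R,4aR,5R,8aR)-5-ethenyl-1,4a-dimethyl-6-methylidenedecahydronaphthalen-1-yl]methanol
Product: 16 [(1R,4aR,5R,8aR)-5-ethenyl-1,4a-dimethyl-6-methylidenedecahydronaphthalen-1-yl]methyl acetate
Conditions: Ac2O, pyridine, DMAP (cat.), rt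
Reagents that add atoms: acetic anhydride, CC(=O)OC(C)=O
Why: DMAP-catalysed acylation of the neopentyl primary alcohol.

Step 13
Reactants: 16 [(1R,4aR,5R,8aR)-5-ethenyl-1,4a-dimethyl-6-methylidenedecahydronaphthalen-1-yl]methyl acetate; 17 3-bromofuran-2(5H)-one
Product: 19 [(1R,4aS,5R,8aR)-1,4a-dimethyl-6-methylidene-5-[2-(2-oxo-2,5-dihydrofuran-3-yl)ethyl]decahydronaphthalen-1-yl]methyl acetate (CNP0350004.1), via B-alkyl-9-BBN borane 18 (not isolated)
Conditions: 9-BBN (1.2 equiv), THF, 0 °C to rt; then 17, PdCl2(dppf) (5 mol %), K3PO4 (3 M aq.), DMF, rt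
Reagents that add atoms: none
Why: Anti-Markovnikov hydroboration by 9-BBN should favour the unhindered vinyl group over the exocyclic alkene flanked by C-7 and C-9, and B-alkyl Suzuki–Miyaura coupling of the primary alkylborane with the α-bromo butenolide forms C12–C13; the acetate and lactone should survive aqueous K3PO4 at room temperature.

Compound list
1 | (R)-(−)-carvone, (5R)-2-methyl-5-(prop-1-en-2-yl)cyclohex-2-en-1-one | CC1=CC[C@H](CC1=O)C(C)=C | starting material
2 | (5R)-2-methyl-5-(2-methyloxiran-2-yl)cyclohex-2-en-1-one (oxirane epimers) | CC1=CC[C@H](CC1=O)C1(C)CO1 | intermediate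
3 | 2-[(1R)-4-methyl-5-oxocyclohex-3-en-1-yl]propanal (C-2 epimers) | CC1=CC[C@H](CC1=O)C(C)C=O | intermediate
4 | methyl 2-[(1R)-4-methyl-5-oxocyclohex-3-en-1-yl]propanoate (C-2 epimers) | CC1=CC[C@H](CC1=O)C(C)C(=O)OC | intermediate
5 | 1-chloro-3-iodopropane | ClCCCI | starting material
6 | methyl 2-[(1R)-2-(3-chloropropyl)-4-methyl-3-oxocyclohex-4-en-1-yl]propanoate (C-10 chloropropyl keto ester) | CC1=CC[C@H](C(CCCCl)C1=O)C(C)C(=O)OC | intermediate (not isolated)
7 | methyl (1R,8aR)-1,6-dimethyl-5-oxo-1,2,3,4,4a,5,8,8a-octahydronaphthalene-1-carboxylate (C-4a epimers; ester cis to H-8a) | CC1=CC[C@H]2[C@](C)(C(=O)OC)CCCC2C1=O | intermediate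
8 | methyl (1R,4aR,8aR)-1,4a,6-trimethyl-5-oxo-1,2,3,4,4a,5,8,8a-octahydronaphthalene-1-carboxylate (cis-fused; angular methyl, H-8a and ester on one face) | CC1=CC[C@H]2[C@](C)(C(=O)OC)CCC[C@@]2(C)C1=O | intermediate
9 | lithium enolate of the 7,8-dihydro ketone derived from 8 (C8–C9 enolate, labdane numbering) | CC1CC[C@H]2[C@](C)(C(=O)OC)CCC[C@@]2(C)C=1[O-].[Li+] | intermediate (not isolated)
10 | methyl (1R,4aR,8aR)-1,4a,6-trimethyl-5-(trifluoromethanesulfonyloxy)-1,2,3,4,4a,7,8,8a-octahydronaphthalene-1-carboxylate | CC1CC[C@H]2[C@](C)(C(=O)OC)CCC[C@@]2(C)C=1OS(=O)(=O)C(F)(F)F | intermediate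
11 | methyl (1R,4aS,8aR)-1,4a,6-trimethyl-1,2,3,4,4a,7,8,8a-octahydronaphthalene-1-carboxylate | CC1CC[C@H]2[C@](C)(C(=O)OC)CCC[C@@]2(C)C=1 | intermediate
12 | methyl (1R,4aR,5R,8aR)-5-(hydroxymethyl)-1,4a-dimethyl-6-methylidenedecahydronaphthalene-1-carboxylate | C=C1CC[C@H]2[C@](C)(C(=O)OC)CCC[C@@]2(C)[C@@H]1CO | intermediate
13 | methyl (1R,4aR,5R,8aR)-5-formyl-1,4a-dimethyl-6-methylidenedecahydronaphthalene-1-carboxylate | C=C1CC[C@H]2[C@](C)(C(=O)OC)CCC[C@@]2(C)[C@@H]1C=O | intermediate
14 | methyl (1R,4aR,5R,8aR)-5-ethenyl-1,4a-dimethyl-6-methylidenedecahydronaphthalene-1-carboxylate | C=C1CC[C@H]2[C@](C)(C(=O)OC)CCC[C@@]2(C)[C@@H]1C=C | intermediate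
15 | [(1R,4aR,5R,8aR)-5-ethenyl-1,4a-dimethyl-6-methylidenedecahydronaphthalen-1-yl]methanol | C=C1CC[C@H]2[C@](C)(CO)CCC[C@@]2(C)[C@@H]1C=C | intermediate
16 | [(1R,4aR,5R,8aR)-5-ethenyl-1,4a-dimethyl-6-methylidenedecahydronaphthalen-1-yl]methyl acetate | C=C1CC[C@H]2[C@](C)(COC(C)=O)CCC[C@@]2(C)[C@@H]1C=C | intermediate
17 | 3-bromofuran-2(5H)-one | BrC1=CCOC1=O | starting material
18 | B-alkyl-9-BBN from hydroboration of the vinyl group of 16 | C=C1CC[C@H]2[C@](C)(COC(C)=O)CCC[C@@]2(C)[C@@H]1CCB1C2CCCC1CCC2 | intermediate (not isolated)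
19 | [(1R,4aS,5R,8aR)-1,4a-dimethyl-6-methylidene-5-[2-(2-oxo-2,5-dihydrofuran-3-yl)ethyl]decahydronaphthalen-1-yl]methyl acetate (CNP0350004.1) | C=C1CC[C@H]2[C@](C)(COC(C)=O)CCC[C@@]2(C)[C@@H]1CCC1=CCOC1=O | target

Total step count: 13. Longest linear sequence: 13 steps (from 1).

Steps most likely to fail

Step 4. The two enolates and the two halide ends may not pair in the intended order: a second alkylation at C-10, O-alkylation of the ketone enolate by the tethered chloride, or slow closure of the hindered ester enolate onto a chloride. The fallback sets out from 4 and makes the two bonds in separate, isolated operations with a masked second electrophile. The α′-enolate of 4 (LiN(i-Pr)2, THF, −78 °C) would be alkylated with tert-butyl(3-iodopropoxy)dimethylsilane to give methyl 2-[(1R)-2-{3-[tert-butyl(dimethyl)silyloxy]propyl}-4-methyl-3-oxocyclohex-4-en-1-yl]propanoate F1. Ph3PBr2 in CH2Cl2 would convert the silyl ether directly into methyl 2-[(1R)-2-(3-bromopropyl)-4-methyl-3-oxocyclohex-4-en-1-yl]propanoate F2. The bromide would then be closed with LiN(i-Pr)2 (2.2 equiv) in THF/DMPU between −78 and 0 °C, where the ester enolate alkylates and the lithium ketone enolate should stay inert. The fallback comes back to the route at 7.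

Step 8. The hindered C-9 terminus may react too slowly with the formaldehyde–aluminium complex, or the developing C-8 cation may lose a hydrogen from C-7 or capture chloride instead of taking the C-17 hydrogen. The fallback sets out from 11 and uses a more reactive enophile followed by excision of the extra carbon. A glyoxylate–ene reaction (ethyl glyoxylate, SnCl4, CH2Cl2, −78 °C) should give methyl (1R,4aR,5R,8aR)-5-(2-ethoxy-1-hydroxy-2-oxoethyl)-1,4a-dimethyl-6-methylidenedecahydronaphthalene-1-carboxylate F3 (carbinol centre unassigned). LiAlH4 would reduce both esters to [(1R,4aR,5R,8aR)-5-(1,2-dihydroxyethyl)-1,4a-dimethyl-6-methylidenedecahydronaphthalen-1-yl]methanol F4. NaIO4 in THF/H2O would cleave the 1,2-diol to (1R,4aR,5R,8aR)-5-(hydroxymethyl)-5,8a-dimethyl-2-methylidenedecahydronaphthalene-1-carbaldehyde F5. Wittig methylenation as in step 10, with excess ylide, then comes back to the route at 15.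

Step 13. 9-BBN may also hydroborate the exocyclic alkene, and the B-alkyl transmetalation may be slower than base-induced decomposition of the bromobutenolide. The fallback sets out from 16 and forms C12–C13 by enolate alkylation instead of cross-coupling. Hydroboration with the more discriminating disiamylborane and oxidation with NaBO3·4H2O should give [(1R,4aS,5R,8aR)-5-(2-hydroxyethyl)-1,4a-dimethyl-6-methylidenedecahydronaphthalen-1-yl]methyl acetate F6. I2, PPh3 and imidazole would give [(1R,4aS,5R,8aR)-5-(2-iodoethyl)-1,4a-dimethyl-6-methylidenedecahydronaphthalen-1-yl]methyl acetate F7. Alkylation of the lithium enolate of 3-(phenylselanyl)oxolan-2-one (LiN(SiMe3)2, THF/DMPU) with F7 would give [(1R,4aS,5R,8aR)-1,4a-dimethyl-6-methylidene-5-{2-[2-oxo-3-(phenylselanyl)oxolan-3-yl]ethyl}decahydronaphthalen-1-yl]methyl acetate F8. Oxidation with H2O2 and syn-elimination of the selenoxide towards the ring CH2 comes back to the route at 19.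

Further compounds
F1 | step 4 | methyl 2-[(1R)-2-{3-[tert-butyl(dimethyl)silyloxy]propyl}-4-methyl-3-oxocyclohex-4-en-1-yl]propanoate | CC1=CC[C@H](C(CCCO[Si](C)(C)C(C)(C)C)C1=O)C(C)C(=O)OC
F2 | step 4 | methyl 2-[(1R)-2-(3-bromopropyl)-4-methyl-3-oxocyclohex-4-en-1-yl]propanoate | CC1=CC[C@H](C(CCCBr)C1=O)C(C)C(=O)OC
F3 | step 8 | methyl (1R,4aR,5R,8aR)-5-(2-ethoxy-1-hydroxy-2-oxoethyl)-1,4a-dimethyl-6-methylidenedecahydronaphthalene-1-carboxylate | C=C1CC[C@H]2[C@](C)(C(=O)OC)CCC[C@@]2(C)[C@@H]1C(O)C(=O)OCC
F4 | step 8 | [(1R,4aR,5R,8aR)-5-(1,2-dihydroxyethyl)-1,4a-dimethyl-6-methylidenedecahydronaphthalen-1-yl]methanol | C=C1CC[C@H]2[C@](C)(CO)CCC[C@@]2(C)[C@@H]1C(O)CO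
F5 | step 8 | (1R,4aR,5R,8aR)-5-(hydroxymethyl)-5,8a-dimethyl-2-methylidenedecahydronaphthalene-1-carbaldehyde | C=C1CC[C@H]2[C@](C)(CO)CCC[C@@]2(C)[C@@H]1C=O
F6 | step 13 | [(1R,4aS,5R,8aR)-5-(2-hydroxyethyl)-1,4a-dimethyl-6-methylidenedecahydronaphthalen-1-yl]methyl acetate | C=C1CC[C@H]2[C@](C)(COC(C)=O)CCC[C@@]2(C)[C@@H]1CCO
F7 | step 13 | [(1R,4aS,5R,8aR)-5-(2-iodoethyl)-1,4a-dimethyl-6-methylidenedecahydronaphthalen-1-yl]methyl acetate | C=C1CC[C@H]2[C@](C)(COC(C)=O)CCC[C@@]2(C)[C@@H]1CCI
F8 | step 13 | [(1R,4aS,5R,8aR)-1,4a-dimethyl-6-methylidene-5-{2-[2-oxo-3-(phenylselanyl)oxolan-3-yl]ethyl}decahydronaphthalen-1-yl]methyl acetate | C=C1CC[C@H]2[C@](C)(COC(C)=O)CCC[C@@]2(C)[C@@H]1CCC1([Se]c3ccccc3)CCOC1=O
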